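If a single-handed catalyst resolves a racemate while its products interconvert, the product excess I read is what was made minus what has since been lost, so I reckoned the loss as a correction to the main reckoning. Amounts are fractions of the two substrates charged together.

| setting | noon | spring | flask |
|---|---|---|---|
| left-handed substrate | 18 mM | 36 mM | 18 mM |
| right-handed substrate | 18 mM | 36 mM | 18 mM |
| reagent | 21.6 mM | 21.6 mM | 21.6 mM |
| precatalyst | 0.18 mM | 0.18 mM | 0.18 mM |
| added ligand | 0.11 mM | 0.11 mM | 0.11 mM |
| remark | the very flask that is asked about, followed so far | run made earlier |  |
| time |  |  | 15 h |

- noon (time / h: left-handed product / %, right-handed product / %): 2.00: 6.5, 0.9; 4.00: 14.6, 4.2; 6.00: 22.9, 8.0; 8.00: 27.9, 11.8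
- spring (time / h: left-handed product / %, right-handed product / %): 0.833: 1.3, 0.3; 2.00: 4.8, 1.2; 5.00: 14.7, 5.5; 10.0: 18.0, 9.5

(standard deviation of a reading: 0.5 percentage points)

- catalyst is single-handed; left-handed substrate and right-handed substrate are mirror images of each other, charged as a racemate, each of them at the stated concentration
- the earlier runs were read with a standard deviation of 0.5 percentage points
- steps that have been proposed: reagent + catalyst + left-handed substrate -> catalyst + left-handed product; reagent + catalyst + right-handed substrate -> catalyst + right-handed product; left-handed product <-> right-handed product; precatalyst -> catalyst; catalyst + added ligand <-> idle complex
- an excess is the difference of the two amounts in percent of their sum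
- an excess is below zero if the other one leads

1. excess of left-handed product over right-handed product in the product at 50 min
2. excess of left-handed product over right-handed product in the product at 15 h
3. part of the left-handed substrate and right-handed substrate charged together that has reacted at 15 h

1. Main step. Reagent was charged at less than the two substrates together, so it is the limiting reagent and allows a conversion of 60.0%. Noon stood at 39.7% after 8.00 h. The unused allowance in the last noon readings had been falling at 0.180 /h, and continuing that rate I put noon at 54.2% at 15 h.

2. Selectivity. Pooling both runs at 2.00 h, I read a selectivity factor of 5.38, so an excess made of 68.7%. The favoured substrate thins as a resolution proceeds, so for noon's product after 8.00 h I guessed half of that excess. Before counting any loss, noon's left-minus-right product difference of 16 percentage points then grows to 21 points, an excess of 38.7%.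

3. Racemization. The spring readings stood at 27.5% converted by 10.0 h, less than noon's 39.7%, so as a rough value I kept the full excess made there. Its product grew by 7.3 points from 5.00 h to 10.0 h, yet the difference went from 9.2 points to 8.5 points. That shortfall, over the mean difference and the time, gives the share of the product difference lost per hour, 0.129 /h, a reading.

4. Noon's old difference keeps 40.5%, and new product, spread evenly, keeps 65.8%. That leaves 9.8 points, an excess of 18.1%. A rate rising in proportion to time gives product a mean age of a third of its time; taking that for the early hours moved my reading to 72.4% at 50 min.

The forecast gave 62%, 21% and 52%, holding that “The falling excess in spring after the reagent is nearly gone shows product racemization”.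

The flask gave 71.5%, 18.2% and 54.3%.

    reagent + catalyst + left-handed substrate → catalyst + left-handed product (k = 9800 /M²/min)
    reagent + catalyst + right-handed substrate → catalyst + right-handed product (k = 1420 /M²/min)
    left-handed product ⇌ right-handed product (k = 9.93 × 10⁻⁴ /min)
    precatalyst → catalyst (k = 0.00187 /min)
    catalyst + added ligand ⇌ idle complex (K = 49400 /M, k = 914 /M/min)

In the flask less of the left-handed substrate than of the right-handed remained, 15% against 76% of their own charges. The gap between them, 30 points of both charged together, equals the product difference ever made, of which 9.9 points stood at 15.0 h. Dividing the loss between these two by 0.129 /h and 15 h gives a mean difference over the run of 11 points; straight lines from zero through the differences at 7.50 h and 15.0 h average 11 points.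

For the neighbour flask with 13 mM of reagent the allowance is 36.1%, and I took product of excess 68.7% as made evenly over the run, so aged half of 15 h, which keeps an excess of 26.1%. That flask computed to 23.0% at 35.1% conversion.

(The runs are simulated for substances that don't exist, and the scatter is random.)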